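The plan rests on cutting the (S)-3-oxygenated butanoyl ester on the C4 oxygen of benzene ring A into a phenol, carbon monoxide and (S)-propylene oxide: chain carbons C2–C4 with the C3 oxygen are the epoxide, carbonyl C1 is CO. A single cobalt-catalysed carbonylative epoxide opening should forge the C1–C2 bond and the C1–O(aryl) ester bond at once, close no ring, and pass the epoxide methine untouched into chain stereocentre C3. Its precursor is methyl (E)-3-bromo-4-hydroxycinnamate, whose bromine ortho to the phenol is kept as the handle for a late, base-free Stille attachment of the (E)-3-hydroxy-3-methylbutenyl arm at C3 of ring A.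

Key step: step 2

Remark: the single stereocentre is taken as (S) and both alkenes as E, as the SMILES specifies; methyl (triphenylphosphoranylidene)acetate, Bu3SnH and the catalysts are taken as bought reagents.

Step 1
Reactants: 1 3-bromo-4-hydroxybenzaldehyde
Product: 2 methyl (E)-3-(3-bromo-4-hydroxyphenyl)prop-2-enoate
Conditions: Ph3P=CHCO2Me (1.2 equiv), toluene, 90 °C
Reagents that add atoms: methyl (triphenylphosphoranylidene)acetate, COC(=O)C=P(c1ccccc1)(c1ccccc1)c1ccccc1
Why: Wittig olefination with an ester-stabilised ylide, which should give the E-cinnamate; proton exchange between the phenol and the ylide is reversible, so the free phenol needs no protection.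

Step 2
Reactants: 2 methyl (E)-3-(3-bromo-4-hydroxyphenyl)prop-2-enoate, 3 (S)-propylene oxide [(S)-2-methyloxirane], 4 carbon monoxide
Product: 5 methyl (E)-3-[3-bromo-4-[(S)-3-hydroxybutanoyloxy]phenyl]prop-2-enoate
Conditions: Co2(CO)8 (5 mol %), 3-hydroxypyridine (10 mol %), CO (40 bar), 3 (1.5 equiv), dry THF, 60 °C, stopped when 2 is consumed
Reagents that add atoms: none
Why: Proposed new method: 3-hydroxypyridine disproportionates Co2(CO)8 to the Co(CO)4 anion, which opens the hydrogen-bond-activated epoxide 3 by SN2 attack at its CH2 carbon; migratory insertion of CO gives the (S)-3-hydroxybutanoyl cobalt tetracarbonyl, and the pyridinium aryloxide of 2 attacks this acyl to release ester 5 and HCo(CO)4, which the base returns to the anion. The closest known reaction type is the cobalt-catalysed carbonylative opening of enantiopure terminal epoxides in the presence of alcohols (alkoxycarbonylation) to beta-hydroxy esters; the new element is a phenol as the acyl acceptor. No ring is closed: the oxirane is opened and the chain stays acyclic. No stereocentre is created; chain C3 is the epoxide methine, whose C–O and C–CH3 bonds are never broken, so (S)-3 should give the (S)-ester with the CIP order O > CH2 > CH3 unchanged. Two selectivities are needed: attack at the unsubstituted epoxide carbon, which the methyl group enforces sterically, and capture of the acyl cobalt by aryloxide faster than direct etherification of the phenol by the epoxide, beta-lactone closure or acylation of the product's own hydroxyl; the acidity of the ortho-bromo, para-acrylate phenol (readily ionised by the pyridine, yet a poor nucleophile toward an unactivated epoxide at 60 °C) is expected to favour this. The aryl bromide and the cinnamate should be inert to the Co(CO)4 anion under thermal conditions.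

Step 3
Reactants: 5 methyl (E)-3-[3-bromo-4-[(S)-3-hydroxybutanoyloxy]phenyl]prop-2-enoate
Product: 6 methyl (E)-3-[4-[(S)-3-acetoxybutanoyloxy]-3-bromophenyl]prop-2-enoate
Conditions: Ac2O (1.5 equiv), pyridine (3 equiv), CH2Cl2, 0 °C to rt
Reagents that add atoms: acetic anhydride, CC(=O)OC(C)=O
Why: O-acetylation of the secondary carbinol (nucleophilic acyl substitution at the anhydride) leaves the C3–O bond untouched, so the (S) centre is retained; omitting DMAP and working cold should spare the activated aryl ester from acyl exchange and the product from E1cB loss of acetic acid.

Step 4
Reactants: 7 2-methylbut-3-yn-2-ol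
Product: 8 (E)-2-methyl-4-(tributylstannyl)but-3-en-2-ol
Conditions: Bu3SnH (1.1 equiv, slow addition), PdCl2(PPh3)2 (2 mol %), THF, 0 °C to rt
Reagents that add atoms: tributyltin hydride, CCCC[SnH](CCCC)CCCC
Why: Palladium-catalysed hydrostannation adds Sn–H syn across the terminal alkyne with tin on the terminal carbon, away from the bulky tertiary carbinol, which should give the E-alkenylstannane; any internal regioisomer should be removable by chromatography.

Step 5
Reactants: 6 methyl (E)-3-[4-[(S)-3-acetoxybutanoyloxy]-3-bromophenyl]prop-2-enoate, 8 (E)-2-methyl-4-(tributylstannyl)but-3-en-2-ol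
Product: 9 methyl (E)-3-[4-[(S)-3-acetoxybutanoyloxy]-3-[(E)-3-hydroxy-3-methylbut-1-enyl]phenyl]prop-2-enoate (CNP0325017.1)
Conditions: 8 (1.2 equiv), Pd(PPh3)4 (5 mol %), degassed toluene, 95 °C
Reagents that add atoms: none
Why: Stille coupling: oxidative addition of the electron-poor aryl bromide to zerovalent palladium, tin-to-palladium transfer of the alkenyl group with retention of E geometry, and reductive elimination; the neutral, base-free medium should leave the aryl ester, the beta-acetoxy group, the acrylate and the tertiary allylic alcohol intact, and no stereocentre is involved.

Compound list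
1 | 3-bromo-4-hydroxybenzaldehyde | O=Cc1ccc(O)c(Br)c1 | starting material
2 | methyl (E)-3-(3-bromo-4-hydroxyphenyl)prop-2-enoate | COC(=O)/C=C/c1ccc(O)c(Br)c1 | intermediate
3 | (S)-propylene oxide | C[C@H]1CO1 | starting material
4 | carbon monoxide | [C-]#[O+] | starting material
5 | methyl (E)-3-[3-bromo-4-[(S)-3-hydroxybutanoyloxy]phenyl]prop-2-enoate | COC(=O)/C=C/c1ccc(OC(=O)C[C@H](C)O)c(Br)c1 | intermediate
6 | methyl (E)-3-[4-[(S)-3-acetoxybutanoyloxy]-3-bromophenyl]prop-2-enoate | COC(=O)/C=C/c1ccc(OC(=O)C[C@H](C)OC(C)=O)c(Br)c1 | intermediate
7 | 2-methylbut-3-yn-2-ol | C#CC(C)(C)O | starting material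
8 | (E)-2-methyl-4-(tributylstannyl)but-3-en-2-ol | CCCC[Sn](CCCC)(CCCC)/C=C/C(C)(C)O | intermediate
9 | methyl (E)-3-[4-[(S)-3-acetoxybutanoyloxy]-3-[(E)-3-hydroxy-3-methylbut-1-enyl]phenyl]prop-2-enoate | COC(=O)/C=C/c1ccc(OC(=O)C[C@H](C)OC(C)=O)c(/C=C/C(C)(C)O)c1 | target

Total step count: 5
Longest linear sequence: 4 steps (steps 1, 2, 3 and 5; step 4 is a one-step side branch)

Steps most likely to fail

1. Step 2 (Proposed new method). Three processes could defeat it:
- the phenol may open the epoxide directly to an aryl ether;
- the hydroxyacyl cobalt may be diverted into beta-lactone closure or oligoester growth on the product hydroxyl;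
- the weakly nucleophilic aryloxide may fail to cleave the acyl, so that the catalyst does not turn over.

Fallback, known chemistry: it sets out from phenol 2 and comes back to the route at acetate 6, replacing steps 2 and 3. Commercial (S)-3-hydroxybutanoic acid is O-acetylated with acetyl chloride (neat, 0 °C to rt, aqueous work-up) to (S)-3-acetoxybutanoic acid F1. F1 is then joined to 2 by Steglich esterification (DCC, 5 mol % DMAP, CH2Cl2, −10 °C), which should give 6 with the stereocentre bought instead of made. Carbodiimide coupling of 3-acyloxy acids is an established operation; beta-elimination to the crotonate is the side reaction to suppress, hence the low temperature and the catalytic amount of DMAP.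

2. Step 5. Transmetalation at the ortho-substituted arylpalladium bromide may be slow, which leaves room for protodestannylation and stannane homocoupling. Thermal loss of acetic acid from the beta-acetoxy ester at 95 °C is the second concern.

Fallback: it sets out from bromide 6 and comes back at target 9. A Mizoroki–Heck reaction of 6 with commercial 2-methylbut-3-en-2-ol (1.5 equiv; Pd(P(t-Bu)3)2 3 mol %, Cy2NMe 1.1 equiv, dioxane, rt to 40 °C) should arylate the terminal alkene carbon. Beta-hydride elimination can then only take the benzylic hydrogen, because the carbinol carbon bears none, so the E-alkene of 9 should form directly. No organotin reagent is needed, and the hindered amine at near-ambient temperature limits the risk to the base-sensitive ester.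

3. Step 1. Proton transfer from the acidic bromophenol to the ylide converts the aldehyde into its deactivated phenoxide, which may stall the olefination and erode E selectivity if the reaction is forced.

Fallback: it sets out from aldehyde 1 and comes back at ester 2. Knoevenagel–Doebner condensation of 1 with malonic acid (pyridine, catalytic piperidine, 90 °C) should give, with decarboxylation, (E)-3-(3-bromo-4-hydroxyphenyl)prop-2-enoic acid F2. Fischer esterification of F2 (MeOH, catalytic H2SO4, reflux) should then deliver 2.

Further compounds
F1 | step 2 | (S)-3-acetoxybutanoic acid | OC(=O)C[C@H](C)OC(C)=O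
F0 | step 5 | none | none
F2 | step 1 | (E)-3-(3-bromo-4-hydroxyphenyl)prop-2-enoic acid | OC(=O)/C=C/c1ccc(O)c(Br)c1
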